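**Plan**
- Ring A carries the C1' acyl carbon and the C2' hydroxyl on neighbouring carbons, with the C6' methoxy beside C1' and the C3' side chain beside C2'. The retrosynthesis therefore cuts C2'–O and C1'–C(=O) together, back to a C1'–C2' aryne of ring A and a cinnamate.
- Further cuts: the C3'–CH2 bond (Negishi coupling), the bond between the side-chain methine and its prenyl arm (auxiliary-controlled alkylation), and the Cα=Cβ bond of the cinnamic acid (Knoevenagel–Doebner).
- Forward: (S)-lavandulyl iodide is made in 4 steps. 5-Methoxyresorcinol is turned into a carbamate/MOM arene, brominated between the two oxygens and coupled with the chain. It is then silylated next to the carbamate; epoxidation and hydride treatment hydrate the prenyl arm and free the phenol, which is triflated.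
- The aryne insertion then joins ring A to the complete E-cinnamoyl unit, and mild acid removes all protecting groups. No ring is formed anywhere in the route.
- The single stereocenter comes from the (S)-4-benzyloxazolidinone-directed deconjugative prenylation; the E-olefin comes from the Doebner condensation.

Key step: step 16

Remark: the side-chain carbon of the target is R; the same spatial arrangement is labelled S in imide 7, alcohol 8, iodide 9 and epoxide 20 only because the CIP ranking of the arms changes.

**Route**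

Step 1
Reactants: 1 (S)-4-benzyloxazolidin-2-one; 2 3-methylbut-2-enoyl chloride
Product: 4 (4S)-4-benzyl-3-(3-methylbut-2-enoyl)-1,3-oxazolidin-2-one, via N-lithiated oxazolidinone 3 (not isolated)
Conditions: n-BuLi, THF, −78 °C; then 2, −78 → 0 °C
Reagents that add atoms: none
Why: N-acylation of the lithiated Evans oxazolidinone with an acid chloride is standard and leaves the C4 stereocenter untouched.

Step 2
Reactants: 4 (4S)-4-benzyl-3-(3-methylbut-2-enoyl)-1,3-oxazolidin-2-one; 5 prenyl bromide
Product: 7 (4S)-4-benzyl-3-[(2S)-5-methyl-2-(prop-1-en-2-yl)hex-4-enoyl]-1,3-oxazolidin-2-one, via sodium Z-dienolate 6 (not isolated)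
Conditions: NaN(SiMe3)2 (1.05 equiv), THF, −78 °C; then 5, −78 → −40 °C
Reagents that add atoms: none
Why: γ-deprotonation gives the sodium-chelated Z-dienolate, which is alkylated at the α-carbon on the face opposite the C4 benzyl group (Evans deconjugative asymmetric alkylation, the established entry to lavandulol), so the auxiliary sets the S α-center while the double bond moves out of conjugation and becomes the isopropenyl group.

Step 3
Reactants: 7 (4S)-4-benzyl-3-[(2S)-5-methyl-2-(prop-1-en-2-yl)hex-4-enoyl]-1,3-oxazolidin-2-one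
Product: 8 (S)-lavandulol [(2S)-5-methyl-2-(prop-1-en-2-yl)hex-4-en-1-ol]
Conditions: LiBH4, H2O (1 equiv), Et2O, 0 °C
Reagents that add atoms: none
Why: LiBH4 reductive cleavage of an N-acyl oxazolidinone attacks the exocyclic carbonyl without enolisation, so the β,γ-unsaturated α-center should survive and the auxiliary is returned.

Step 4
Reactants: 8 (S)-lavandulol
Product: 9 (S)-lavandulyl iodide [(2S)-1-iodo-5-methyl-2-(prop-1-en-2-yl)hex-4-ene]
Conditions: I2, PPh3, imidazole, CH2Cl2, 0 °C → rt
Reagents that add atoms: iodine, II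
Why: Appel-type iodination of a primary alcohol is an SN2 displacement at the CH2 carbon and does not touch the neighbouring stereocenter or the two alkenes.

Step 5
Reactants: 10 5-methoxyresorcinol
Product: 11 3-hydroxy-5-methoxyphenyl N,N-diethylcarbamate
Conditions: Et2NCOCl (0.9 equiv), K2CO3, MeCN, reflux
Reagents that add atoms: diethylcarbamoyl chloride, CCN(CC)C(Cl)=O
Why: O-carbamoylation of one of two equivalent phenols with a deficit of reagent is a statistical desymmetrisation whose mono-product should be separable from the bis-carbamate and from recoverable 10.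

Step 6
Reactants: 11 3-hydroxy-5-methoxyphenyl N,N-diethylcarbamate
Product: 12 3-methoxy-5-(methoxymethoxy)phenyl N,N-diethylcarbamate
Conditions: MOMCl, iPr2NEt, CH2Cl2, 0 °C → rt
Reagents that add atoms: chloromethyl methyl ether, COCCl
Why: Williamson-type alkylation of the remaining phenol installs a base-stable ether that also serves as an ortho-directing group.

Step 7
Reactants: 12 3-methoxy-5-(methoxymethoxy)phenyl N,N-diethylcarbamate
Product: 14 2-bromo-5-methoxy-3-(methoxymethoxy)phenyl N,N-diethylcarbamate, via aryllithium 13 (not isolated)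
Conditions: s-BuLi, TMEDA, THF, −78 °C; then BrCCl2CCl2Br, −78 °C
Reagents that add atoms: 1,2-dibromo-1,1,2,2-tetrachloroethane, BrC(Cl)(Cl)C(Cl)(Cl)Br
Why: Directed ortho-metalation takes place at the ring carbon flanked by the two strongest directors (O-carbamate and OMOM), and the aryllithium is brominated at −78 °C before an anionic ortho-Fries shift can start.

Step 8
Reactants: 9 (S)-lavandulyl iodide; 14 2-bromo-5-methoxy-3-(methoxymethoxy)phenyl N,N-diethylcarbamate
Product: 17 5-methoxy-3-(methoxymethoxy)-2-[(2R)-5-methyl-2-(prop-1-en-2-yl)hex-4-en-1-yl]phenyl N,N-diethylcarbamate, via alkyllithium 15 (not isolated), via alkylzinc chloride 16 (not isolated)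
Conditions: 9, t-BuLi (2.1 equiv), Et2O, −78 °C; ZnCl2, THF, −78 °C → rt; then 14, Pd(OAc)2 (5 mol %), SPhos (10 mol %), THF, 50 °C
Reagents that add atoms: none
Why: Negishi sp3–sp2 coupling: iodine–lithium exchange and transmetalation give a primary alkylzinc that the Pd/SPhos catalyst should join to the di-ortho-oxygenated bromide faster than β-hydride elimination, and the stereocenter, one carbon away from zinc, takes no part.

Step 9
Reactants: 17 5-methoxy-3-(methoxymethoxy)-2-[(2R)-5-methyl-2-(prop-1-en-2-yl)hex-4-en-1-yl]phenyl N,N-diethylcarbamate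
Product: 19 3-methoxy-5-(methoxymethoxy)-6-[(2R)-5-methyl-2-(prop-1-en-2-yl)hex-4-en-1-yl]-2-(trimethylsilyl)phenyl N,N-diethylcarbamate, via aryllithium 18 (not isolated)
Conditions: s-BuLi, TMEDA, THF, −78 °C; then Me3SiCl, −78 °C → rt
Reagents that add atoms: chlorotrimethylsilane, C[Si](C)(C)Cl
Why: A second directed ortho-metalation is steered by the O-carbamate, which outranks OMOM, to the C–H between carbamate and OMe, and cold silylation traps the aryllithium before it can rearrange.

Step 10
Reactants: 19 3-methoxy-5-(methoxymethoxy)-6-[(2R)-5-methyl-2-(prop-1-en-2-yl)hex-4-en-1-yl]-2-(trimethylsilyl)phenyl N,N-diethylcarbamate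
Product: 20 6-[(2S)-2-[(3,3-dimethyloxiran-2-yl)methyl]-3-methylbut-3-en-1-yl]-3-methoxy-5-(methoxymethoxy)-2-(trimethylsilyl)phenyl N,N-diethylcarbamate (side-chain methine spatially unchanged; both oxirane epimers)
Conditions: mCPBA (1.05 equiv), CH2Cl2, −20 → 0 °C
Reagents that add atoms: 3-chloroperbenzoic acid, OOC(=O)c1cccc(Cl)c1
Why: Prilezhaev epoxidation is much faster at the electron-rich trisubstituted olefin than at the 1,1-disubstituted isopropenyl group; the oxirane center forms unselectively but is erased in step 11.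

Step 11
Reactants: 20 epoxy carbamate
Product: 21 6-[(2R)-5-hydroxy-5-methyl-2-(prop-1-en-2-yl)hexyl]-3-methoxy-5-(methoxymethoxy)-2-(trimethylsilyl)phenol
Conditions: LiAlH4, THF, 0 °C → reflux
Reagents that add atoms: none
Why: LiAlH4 opens the trisubstituted epoxide by SN2 hydride delivery at the less substituted carbon to give the tertiary alcohol and in the same operation reductively cleaves the aryl carbamate to the phenol, while MOM ether, aryl silane and isopropenyl group are inert to hydride.

Step 12
Reactants: 21 silyl phenol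
Product: 22 6-[(2R)-5-hydroxy-5-methyl-2-(prop-1-en-2-yl)hexyl]-3-methoxy-5-(methoxymethoxy)-2-(trimethylsilyl)phenyl trifluoromethanesulfonate
Conditions: PhNTf2, K2CO3, DMF, rt → 40 °C
Reagents that add atoms: N-phenylbis(trifluoromethanesulfonimide), O=S(=O)(N(c1ccccc1)S(=O)(=O)C(F)(F)F)C(F)(F)F
Why: Sulfonylation of the phenoxide with PhNTf2 under carbonate base is selective for the phenol over the neutral tertiary alcohol and is the usual closing step toward ortho-silylaryl triflates.

Step 13
Reactants: 22 silyl triflate with free tertiary alcohol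
Product: 23 3-methoxy-5-(methoxymethoxy)-6-[(2R)-5-methyl-2-(prop-1-en-2-yl)-5-(triethylsilyloxy)hexyl]-2-(trimethylsilyl)phenyl trifluoromethanesulfonate
Conditions: Et3SiOTf (1.2 equiv), 2,6-lutidine, CH2Cl2, −78 °C
Reagents that add atoms: triethylsilyl trifluoromethanesulfonate, CC[Si](CC)(CC)OS(=O)(=O)C(F)(F)F
Why: Silyl triflate/lutidine silylation is the standard protection of a tertiary alcohol and at −78 °C outruns activation of the aryl MOM ether; the TES ether removes the only O–H from the aryne step yet is lost in the mild final acidolysis.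

Step 14
Reactants: 24 2,4-dihydroxybenzaldehyde
Product: 25 2,4-bis(methoxymethoxy)benzaldehyde
Conditions: MOMCl (3 equiv), iPr2NEt, CH2Cl2, 0 °C → reflux
Reagents that add atoms: chloromethyl methyl ether, COCCl
Why: Double MOM etherification with excess reagent also alkylates the hydrogen-bonded 2-hydroxyl.

Step 15
Reactants: 25 2,4-bis(methoxymethoxy)benzaldehyde
Product: 26 (E)-3-[2,4-bis(methoxymethoxy)phenyl]prop-2-enoic acid
Conditions: CH2(CO2H)2, pyridine, piperidine (cat.), 90 °C
Reagents that add atoms: malonic acid, OC(=O)CC(O)=O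
Why: Knoevenagel–Doebner condensation with decarboxylation gives the E-cinnamic acid under pyridine-buffered conditions that MOM ethers tolerate.

Step 16
Reactants: 23 ring A silyl triflate; 26 (E)-3-[2,4-bis(methoxymethoxy)phenyl]prop-2-enoic acid
Product: 30 (E)-1-[2-hydroxy-6-methoxy-4-(methoxymethoxy)-3-[(2R)-5-methyl-2-(prop-1-en-2-yl)-5-(triethylsilyloxy)hexyl]phenyl]-3-[2,4-bis(methoxymethoxy)phenyl]prop-2-en-1-one, via cesium carboxylate 27 (not isolated), via aryne 28 (not isolated), via aryl anion 29 (not isolated)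
Conditions: 26 (2.5 equiv), Cs2CO3 (1.25 equiv), MeOH, rt, evaporate and dry (toluene azeotrope); then 23, CsF (3 equiv), THF, 100 °C, sealed tube; AcOH, 0 °C
Reagents that add atoms: none
Why: Fluoride attacks the C1' silicon and triflate leaves from C2' to give aryne 28; the carboxylate oxygen of 27 adds at C2', and the C1' aryl anion 29 attacks the ester carbonyl (4-exo-trig) to a transient four-membered alkoxide that opens to the ketone and the C2' phenoxide, an anionic-Fries-type 1,3-acyl shift. The closest known reaction type is the fluoride-induced insertion of arynes into the C–O bond of carboxylic acids, which gives ortho-hydroxyaryl ketones and has been run with α,β-unsaturated acids. No ring remains in the product and no stereocenter is created: the side-chain center is remote and the E-olefin is carried in from 26. The regioselectivity needed (oxygen at C2', not C1') rests on the inductively withdrawing C6' methoxy group, which distorts the aryne so that the nucleophile adds at the distal carbon and the charge develops next to OMe, a bias that should override the steric demand of the C3' alkyl group. The chemoselectivity needed (acyl shift instead of protonation, and no oxa-Michael closure) is addressed by using the dry pre-formed cesium carboxylate in THF with the tertiary alcohol silylated, so that no proton donor is present: the aryl anion can only be trapped intramolecularly, and any flavanone enolate reverts to the more stable phenoxide until the cold acetic acid quench. The excess of 27 should outcompete the hindered, cesium-chelated product phenoxide for the aryne.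

Step 17
Reactants: 30 protected 2'-hydroxychalcone
Product: 31 (E)-1-[2,4-dihydroxy-3-[(2R)-5-hydroxy-5-methyl-2-(prop-1-en-2-yl)hexyl]-6-methoxyphenyl]-3-(2,4-dihydroxyphenyl)prop-2-en-1-one (CNP0356464.1)
Conditions: HCl (3 M aq), MeOH, rt
Reagents that add atoms: none
Why: Acid-catalysed acetal methanolysis removes the three aryl MOM ethers and solvolyses the TES ether at room temperature (the usual unmasking of MOM-protected prenylated 2'-hydroxychalcones), conditions under which the hydrogen-bonded chalcone, the isopropenyl group and the tertiary alcohol should persist.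

**Compound list**
1 | (S)-4-benzyloxazolidin-2-one | O=C1N[C@@H](Cc2ccccc2)CO1 | starting material
2 | 3-methylbut-2-enoyl chloride | CC(C)=CC(Cl)=O | starting material
3 | N-lithiated (S)-4-benzyloxazolidin-2-one | O=C1N([Li])[C@@H](Cc2ccccc2)CO1 | intermediate
4 | (4S)-4-benzyl-3-(3-methylbut-2-enoyl)-1,3-oxazolidin-2-one | CC(C)=CC(=O)N1[C@@H](Cc2ccccc2)COC1=O | intermediate
5 | prenyl bromide | CC(C)=CCBr | starting material
6 | sodium Z-dienolate of 4 | C=C(C)/C=C(\[O-])N1[C@@H](Cc2ccccc2)COC1=O.[Na+] | intermediate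
7 | (4S)-4-benzyl-3-[(2S)-5-methyl-2-(prop-1-en-2-yl)hex-4-enoyl]-1,3-oxazolidin-2-one | CC(C)=CC[C@@H](C(C)=C)C(=O)N1[C@@H](Cc2ccccc2)COC1=O | intermediate
8 | (S)-lavandulol, (2S)-5-methyl-2-(prop-1-en-2-yl)hex-4-en-1-ol | CC(C)=CC[C@@H](C(C)=C)CO | intermediate
9 | (S)-lavandulyl iodide, (2S)-1-iodo-5-methyl-2-(prop-1-en-2-yl)hex-4-ene | CC(C)=CC[C@@H](C(C)=C)CI | intermediate
10 | 5-methoxyresorcinol | COc1cc(O)cc(O)c1 | starting material
11 | 3-hydroxy-5-methoxyphenyl N,N-diethylcarbamate | CCN(CC)C(=O)Oc1cc(O)cc(OC)c1 | intermediate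
12 | 3-methoxy-5-(methoxymethoxy)phenyl N,N-diethylcarbamate | CCN(CC)C(=O)Oc1cc(OC)cc(OCOC)c1 | intermediate
13 | 2-lithio derivative of 12 (lithium between carbamate and OMOM) | CCN(CC)C(=O)Oc1cc(OC)cc(OCOC)c1[Li] | intermediate
14 | 2-bromo-5-methoxy-3-(methoxymethoxy)phenyl N,N-diethylcarbamate | CCN(CC)C(=O)Oc1cc(OC)cc(OCOC)c1Br | intermediate
15 | lavandulyllithium from 9 (configuration unchanged) | CC(C)=CC[C@@H](C(C)=C)C[Li] | intermediate
16 | lavandulylzinc chloride from 15 (configuration unchanged) | CC(C)=CC[C@@H](C(C)=C)C[Zn]Cl | intermediate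
17 | 5-methoxy-3-(methoxymethoxy)-2-[(2R)-5-methyl-2-(prop-1-en-2-yl)hex-4-en-1-yl]phenyl N,N-diethylcarbamate | C=C(C)[C@H](CC=C(C)C)Cc1c(OCOC)cc(OC)cc1OC(=O)N(CC)CC | intermediate
18 | aryllithium of 17 (lithium between carbamate and OMe) | C=C(C)[C@H](CC=C(C)C)Cc1c(OCOC)cc(OC)c([Li])c1OC(=O)N(CC)CC | intermediate
19 | 3-methoxy-5-(methoxymethoxy)-6-[(2R)-5-methyl-2-(prop-1-en-2-yl)hex-4-en-1-yl]-2-(trimethylsilyl)phenyl N,N-diethylcarbamate | C=C(C)[C@H](CC=C(C)C)Cc1c(OCOC)cc(OC)c([Si](C)(C)C)c1OC(=O)N(CC)CC | intermediate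
20 | 6-[(2S)-2-[(3,3-dimethyloxiran-2-yl)methyl]-3-methylbut-3-en-1-yl]-3-methoxy-5-(methoxymethoxy)-2-(trimethylsilyl)phenyl N,N-diethylcarbamate, both oxirane epimers | C=C(C)[C@H](CC1OC1(C)C)Cc1c(OCOC)cc(OC)c([Si](C)(C)C)c1OC(=O)N(CC)CC | intermediate
21 | 6-[(2R)-5-hydroxy-5-methyl-2-(prop-1-en-2-yl)hexyl]-3-methoxy-5-(methoxymethoxy)-2-(trimethylsilyl)phenol | C=C(C)[C@H](CCC(C)(C)O)Cc1c(OCOC)cc(OC)c([Si](C)(C)C)c1O | intermediate
22 | 6-[(2R)-5-hydroxy-5-methyl-2-(prop-1-en-2-yl)hexyl]-3-methoxy-5-(methoxymethoxy)-2-(trimethylsilyl)phenyl trifluoromethanesulfonate | C=C(C)[C@H](CCC(C)(C)O)Cc1c(OCOC)cc(OC)c([Si](C)(C)C)c1OS(=O)(=O)C(F)(F)F | intermediate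
23 | 3-methoxy-5-(methoxymethoxy)-6-[(2R)-5-methyl-2-(prop-1-en-2-yl)-5-(triethylsilyloxy)hexyl]-2-(trimethylsilyl)phenyl trifluoromethanesulfonate | C=C(C)[C@H](CCC(C)(C)O[Si](CC)(CC)CC)Cc1c(OCOC)cc(OC)c([Si](C)(C)C)c1OS(=O)(=O)C(F)(F)F | intermediate
24 | 2,4-dihydroxybenzaldehyde | O=Cc1ccc(O)cc1O | starting material
25 | 2,4-bis(methoxymethoxy)benzaldehyde | O=Cc1ccc(OCOC)cc1OCOC | intermediate
26 | (E)-3-[2,4-bis(methoxymethoxy)phenyl]prop-2-enoic acid | OC(=O)/C=C/c1ccc(OCOC)cc1OCOC | intermediate
27 | cesium (E)-3-[2,4-bis(methoxymethoxy)phenyl]prop-2-enoate | [Cs+].[O-]C(=O)/C=C/c1ccc(OCOC)cc1OCOC | intermediate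
28 | C1'–C2' aryne of ring A (3-methoxy-5-(methoxymethoxy)-6-alkyl-1,2-didehydrobenzene, alkyl as in 23) | C=C(C)[C@H](CCC(C)(C)O[Si](CC)(CC)CC)CC1=C(OCOC)C=C(OC)C#C1 | intermediate
29 | cesium C1' aryl anion of the C2' O-aryl cinnamate | C=C(C)[C@H](CCC(C)(C)O[Si](CC)(CC)CC)Cc1c(OCOC)cc(OC)[c-]c1OC(=O)/C=C/c1ccc(OCOC)cc1OCOC.[Cs+] | intermediate
30 | (E)-1-[2-hydroxy-6-methoxy-4-(methoxymethoxy)-3-[(2R)-5-methyl-2-(prop-1-en-2-yl)-5-(triethylsilyloxy)hexyl]phenyl]-3-[2,4-bis(methoxymethoxy)phenyl]prop-2-en-1-one | C=C(C)[C@H](CCC(C)(C)O[Si](CC)(CC)CC)Cc1c(OCOC)cc(OC)c(C(=O)/C=C/c2ccc(OCOC)cc2OCOC)c1O | intermediate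
31 | (E)-1-[2,4-dihydroxy-3-[(2R)-5-hydroxy-5-methyl-2-(prop-1-en-2-yl)hexyl]-6-methoxyphenyl]-3-(2,4-dihydroxyphenyl)prop-2-en-1-one | C=C(C)[C@H](CCC(C)(C)O)Cc1c(O)cc(OC)c(C(=O)/C=C/c2ccc(O)cc2O)c1O | target

**Step count**
Total: 17 steps. Longest linear sequence: 12 steps (steps 1–4, 8–13, 16, 17).

**Steps most likely to fail**

Step 16. The aryl anion may be protonated before the acyl shift, the phenoxide may close onto the enone, or the carboxylate may add at C1'. The fallback sets out from 23 and 26 and stops resisting the ring closure. The free acid is used with CsF in THF at 125 °C, the proton-containing conditions under which unsaturated acids are known to go through insertion and oxa-Michael closure. This should give 2-[2,4-bis(methoxymethoxy)phenyl]-5-methoxy-7-(methoxymethoxy)-8-[(2R)-5-methyl-2-(prop-1-en-2-yl)-5-(triethylsilyloxy)hexyl]chroman-4-one F1 as a pair of C2 epimers. F1 is then opened by base-induced β-elimination (retro-oxa-Michael) with LiN(SiMe3)2 in THF at −78 → 0 °C and quenched cold with AcOH. The route is rejoined at chalcone 30.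

Step 8. Transmetalation and reductive elimination at the doubly ortho-oxygenated aryl palladium may be slow enough for β-hydride elimination, homocoupling or rearrangement of the homoallylic organometallic to take over. The fallback sets out from 9 and 14 and replaces zinc by boron. Iodide 9 is treated with t-BuLi at −78 °C and then 9-methoxy-9-BBN to give lithium B-methoxy-B-[(2S)-5-methyl-2-(prop-1-en-2-yl)hex-4-en-1-yl]-9-borabicyclo[3.3.1]nonan-9-uide F2. F2 is coupled with 14 in a B-alkyl Suzuki–Miyaura reaction (Pd(dppf)Cl2, K3PO4 aq, DMF/THF, rt → 50 °C). The route is rejoined at 17.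

Step 17. Protic acid may promote oxa-Michael closure to the flavanone, capture of a protonated isopropenyl group by a neighbouring phenol, or ionisation of the tertiary alcohol. The fallback sets out from 30 and avoids protic acid. Me3SiOTf with 2,2'-bipyridyl in CH2Cl2 at 0 °C exchanges the aryl MOM ethers for trimethylsilyl ethers, giving the pertrimethylsilylated chalcone F3. Aqueous work-up hydrolyses F3 to the tertiary TES ether of the target F4. The TES group is then removed with pyridine-buffered HF·pyridine in THF at 0 °C, arriving at 31.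

**Further compounds**
F1 | step 16 | 2-[2,4-bis(methoxymethoxy)phenyl]-5-methoxy-7-(methoxymethoxy)-8-[(2R)-5-methyl-2-(prop-1-en-2-yl)-5-(triethylsilyloxy)hexyl]chroman-4-one, both C2 epimers | C=C(C)[C@H](CCC(C)(C)O[Si](CC)(CC)CC)Cc1c(OCOC)cc(OC)c2C(=O)CC(c3ccc(OCOC)cc3OCOC)Oc12
F2 | step 8 | lithium B-methoxy-B-[(2S)-5-methyl-2-(prop-1-en-2-yl)hex-4-en-1-yl]-9-borabicyclo[3.3.1]nonan-9-uide | CC(C)=CC[C@@H](C(C)=C)C[B-]1(OC)C2CCCC1CCC2.[Li+]
F3 | step 17 | tetrakis(trimethylsilyl) ether of the TES-protected target (all four phenols silylated) | C=C(C)[C@H](CCC(C)(C)O[Si](CC)(CC)CC)Cc1c(O[Si](C)(C)C)cc(OC)c(C(=O)/C=C/c2ccc(O[Si](C)(C)C)cc2O[Si](C)(C)C)c1O[Si](C)(C)C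
F4 | step 17 | (E)-1-[2,4-dihydroxy-6-methoxy-3-[(2R)-5-methyl-2-(prop-1-en-2-yl)-5-(triethylsilyloxy)hexyl]phenyl]-3-(2,4-dihydroxyphenyl)prop-2-en-1-one | C=C(C)[C@H](CCC(C)(C)O[Si](CC)(CC)CC)Cc1c(O)cc(OC)c(C(=O)/C=C/c2ccc(O)cc2O)c1O
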